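## Retrosynthetic overview (germacrane numbering)

1. The acetate goes on last. The ten-membered ring (ring B, formed second) is opened at the Z C1=C10 olefin by ring-closing metathesis, giving an acyclic cis-lactone tetraene.
2. Key disconnection: the lactone C6–O bond of ring A (formed first), made by closing a carboxylate onto a π-allylpalladium. Unravelled together with C7–C11, it leads to 2-bromoacrylic acid and an (E,Z)-dienediol.
3. The dienediol is cut at C5–C6 (Suzuki) into two pieces. One is a (Z)-iodoalkenol from propargyl alcohol and butenyl Grignard, which fixes C4=C5 and brings the C15 oxygen. The other is an (S)-homopropargylic alcohol from methacrolein, which sets C9.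
4. The C15 isovalerate is introduced by chemoselective acylation of the primary alcohol after the annulation.

Assumption: the SMILES is read literally. This means the lactone O is on C6, C7 carries C11, the acetate is on C9 and the isovalerate on C15. The configuration is 6R,7R,9S with a cis-fused lactone, C1=C10 is Z (cis inside the ring), and C4=C5 has C6 and C15 on the same side (trans inside the ring).

## Route

Step 1
Reactants: 1 prop-2-yn-1-ol; 2 but-3-enylmagnesium bromide (2.5 equiv)
Product: 4 (Z)-2-(iodomethylidene)hex-5-en-1-ol, via bis(bromomagnesio) alkenyl alkoxide 3 (not isolated)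
Conditions: CuI (10 mol%), THF, -10 °C to rt, 12 h; I2 (1.3 equiv), -78 to 0 °C; H2O, aq Na2S2O3
Reagents that add atoms: iodine, II
Why: Copper-catalysed anti-carbomagnesiation of the propargylic alkoxide gives the chelated alkenylmagnesium with Mg cis to CH2O, so iodinolysis with retention places iodine cis to CH2OH and fixes the C4=C5 geometry (C6 cis to C15).

Step 2
Reactants: 5 methacrolein; 6 allenylboronic acid pinacol ester
Product: 8 (3S)-2-methylhex-1-en-5-yn-3-ol, via homopropargyl pinacol borate 7 (not isolated)
Conditions: (S)-TRIP phosphoric acid (5 mol%), 4 Å MS, toluene, -20 °C, 48 h; aq NaHCO3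
Reagents that add atoms: none
Why: Chiral-phosphoric-acid-catalysed allenylboration (carbonyl propargylation) runs through a closed six-membered transition state, and the (S)-acid directs si-face attack (sense assigned by analogy with aryl and alkenyl aldehydes), which sets C9 as S.

Step 3
Reactants: 8 (3S)-2-methylhex-1-en-5-yn-3-ol; 4 (Z)-2-(iodomethylidene)hex-5-en-1-ol
Product: 10 (3S,5E,7Z)-8-(hydroxymethyl)-2-methyldodeca-1,5,7,11-tetraen-3-ol, via O-boryl (E)-alkenylboronate 9 (not isolated)
Conditions: HBpin (2.2 equiv), Cp2Zr(H)Cl (5 mol%), Et3N (5 mol%), 40 °C, 6 h; then 4 (0.95 equiv), Pd(dppf)Cl2 (3 mol%), K3PO4 (3 M aq, 3 equiv), THF, 45 °C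
Reagents that add atoms: none
Why: Zirconocene-hydride-catalysed syn-hydroboration of the terminal alkyne (much faster than of the 1,1-disubstituted olefin) gives the E-alkenylboronate, and the Suzuki–Miyaura coupling forms C5–C6 with retention on both partners, so the 5E,7Z-diene results and C9 is untouched.

Step 4
Reactants: 10 (3S,5E,7Z)-8-(hydroxymethyl)-2-methyldodeca-1,5,7,11-tetraen-3-ol; 11 2-bromoacrylic acid
Product: 12 (4R,5R)-4-[(2S)-2-hydroxy-3-methylbut-3-en-1-yl]-5-[(1Z)-2-(hydroxymethyl)hexa-1,5-dien-1-yl]-3-methylideneoxolan-2-one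
Conditions: 11 (1.5 equiv, syringe pump), Pd2(dba)3 (2.5 mol%), (R)-BINAP (6 mol%), Ag3PO4 (0.7 equiv), BHT (5 mol%), THF/DMA 4:1, 40 °C, dark
Reagents that add atoms: none
Why: Proposed new method: a ligand-controlled carbo-acyloxylation of an internal 1,1,4-trisubstituted 1,3-diene with 2-bromoacrylic acid, in which zerovalent palladium inserts into C–Br and silver removes bromide to give a cationic (BINAP)Pd-alkenyl that adds syn to the less substituted diene terminus C7 on the face chosen by the ligand (the electron-rich diene beats the isolated vinyl and isopropenyl groups because insertion ends in a stabilised π-allyl), the P,P-chelate blocks inner-sphere delivery so that after rotation about C6–C7 the tethered carboxylate closes the key C6–O bond anti to palladium, this net anti addition across the E C6=C7 bond can give only the cis-lactone (6R,7R), and the fully substituted allyl terminus C4 never becomes σ-bound so the C4=C5 geometry is kept; the closest known reaction types are the Larock heteroannulation of terminal or cyclic 1,3-dienes, the cationic asymmetric Heck reaction and Tsuji–Trost lactonisation.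

Step 5
Reactants: 12 lactone diol; 13 3-methylbutanoyl chloride
Product: 14 [(2Z)-2-(but-3-en-1-yl)-3-{(2R,3R)-3-[(2S)-2-hydroxy-3-methylbut-3-en-1-yl]-4-methylidene-5-oxooxolan-2-yl}prop-2-en-1-yl] 3-methylbutanoate
Conditions: 13 (1.05 equiv), 2,4,6-collidine (2 equiv), CH2Cl2, -78 to -40 °C
Reagents that add atoms: none
Why: In this kinetically controlled acylation (nucleophilic acyl substitution) the primary allylic C15–OH reacts far faster than the secondary C9–OH flanked by the isopropenyl group, and no stereocentre is touched.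

Step 6
Reactants: 14 C15 isovalerate with free C9–OH
Product: 15 (6R,7R,9S)-9-hydroxy-15-(3-methylbutanoyloxy)germacra-1(10),4,11(13)-trien-12,6-olide with C1=C10 Z
Conditions: second-generation Hoveyda–Grubbs catalyst RuCl2(H2IMes)(=CH-C6H4-2-OiPr) (2 x 5 mol%), 1,4-benzoquinone (20 mol%), toluene (1 mM), 60 °C, argon sparge
Reagents that add atoms: none
Why: In this ring-closing metathesis ruthenium loads on the C1 vinyl group, the cis-disposed lactone side chains and the free allylic C9–OH favour closure onto the isopropenyl group, smaller rings would have to hold the trans C4=C5 bond, and a ten-membered ring that already contains one trans olefin should take the new trisubstituted olefin as Z, with no stereocentre touched.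

Step 7
Reactants: 15 macrocyclic C9 alcohol; 16 acetic anhydride
Product: 17 target CNP0398030.1, (6R,7R,9S)-9-acetoxy-15-(3-methylbutanoyloxy)germacra-1(10),4,11(13)-trien-12,6-olide
Conditions: 16 (1.5 equiv), Et3N (2 equiv), DMAP (5 mol%), CH2Cl2, 0 °C, 1 h
Reagents that add atoms: none
Why: DMAP-catalysed O-acetylation takes place at oxygen, so C9 keeps its S configuration, and the mild cold conditions spare the α-methylene lactone and the Cope-prone 1,5-diene.

## Compound list

1 | prop-2-yn-1-ol | C#CCO | starting material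
2 | but-3-enylmagnesium bromide | C=CCC[Mg]Br | starting material
3 | (Z)-bis(bromomagnesio) alkenyl alkoxide | C=CCC/C(CO[Mg]Br)=C/[Mg]Br | intermediate
4 | (Z)-2-(iodomethylidene)hex-5-en-1-ol | C=CCC/C(CO)=C/I | intermediate
5 | methacrolein | C=C(C)C=O | starting material
6 | allenylboronic acid pinacol ester | C=C=CB1OC(C)(C)C(C)(C)O1 | starting material
7 | (3S)-2-methylhex-1-en-5-yn-3-yl pinacol borate | C#CC[C@H](OB1OC(C)(C)C(C)(C)O1)C(C)=C | intermediate
8 | (3S)-2-methylhex-1-en-5-yn-3-ol | C#CC[C@H](O)C(C)=C | intermediate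
9 | O-boryl (E)-alkenylboronate from 8 | CC1(C)OB(/C=C/C[C@H](OB2OC(C)(C)C(C)(C)O2)C(C)=C)OC1(C)C | intermediate
10 | (3S,5E,7Z)-8-(hydroxymethyl)-2-methyldodeca-1,5,7,11-tetraen-3-ol | C=CCC/C(CO)=C/C=C/C[C@H](O)C(C)=C | intermediate
11 | 2-bromoacrylic acid | C=C(Br)C(=O)O | starting material
12 | cis-α-methylene lactone diol (6R,7R,9S) | C=C1C(=O)O[C@H](/C=C(\CO)CCC=C)[C@@H]1C[C@H](O)C(C)=C | intermediate
13 | 3-methylbutanoyl chloride | CC(C)CC(=O)Cl | starting material
14 | C15 isovalerate of 12 | C=C1C(=O)O[C@H](/C=C(\COC(=O)CC(C)C)CCC=C)[C@@H]1C[C@H](O)C(C)=C | intermediate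
15 | macrocyclic C9 alcohol | C=C1C(=O)O[C@@H]2/C=C(\COC(=O)CC(C)C)CC/C=C(/C)[C@@H](O)C[C@H]12 | intermediate
16 | acetic anhydride | CC(=O)OC(C)=O | starting material
17 | CNP0398030.1 | C=C1C(=O)O[C@@H]2/C=C(\COC(=O)CC(C)C)CC/C=C(/C)[C@@H](OC(C)=O)C[C@H]12 | target

## Step count

Total: 7 steps. Longest linear sequence: 6 steps (5 → 8 → 10 → 12 → 14 → 15 → 17).

## The three steps most likely to fail

**Step 4 (the new annulation).**
- Risks: a Heck reaction at the C1 vinyl group instead of the hindered diene, inner-sphere closure to the trans-lactone, and weak facial control. The sense of induction is not predictable, so both BINAP antipodes are run and the one that gives 12 is kept.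
- Fallback, known chemistry only: it sets out from 4 and 8 and comes back at 12.
- Iodine–magnesium exchange on 4 (iPrMgCl·LiCl, 2.1 equiv, THF, -20 °C) followed by DMF gives the (Z)-4-hydroxyenal. It is isolated as its lactol 4-(but-3-en-1-yl)-2,5-dihydrofuran-2-ol F1.
- In parallel, 8 is silylated (TBSCl, imidazole) to tert-butyldimethyl{[(3S)-2-methylhex-1-en-5-yn-3-yl]oxy}silane F2.
- F2 is carboxylated (n-BuLi, then ClCO2Me) to methyl (5S)-5-[(tert-butyldimethylsilyl)oxy]-6-methylhept-6-en-2-ynoate F3.
- F3 is hydroaluminated with iBu2AlH/HMPA and trapped with formaldehyde to give methyl (2Z,5S)-5-[(tert-butyldimethylsilyl)oxy]-2-(hydroxymethyl)-6-methylhepta-2,6-dienoate F4.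
- F4 is brominated (CBr4, PPh3) to methyl (2E,5S)-2-(bromomethyl)-5-[(tert-butyldimethylsilyl)oxy]-6-methylhepta-2,6-dienoate F5.
- The indium-mediated Barbier allylation of F1 with F5 (In powder, THF/H2O) is syn-selective. The adduct lactonises on work-up to the 9-O-TBS ether of 12 F6.
- The remote C9 centre gives little facial bias, so F6 has to be separated from the 6S,7S isomer of the 9-O-TBS ether F7. HF·pyridine then gives 12.

**Step 6 (ring-closing metathesis to a ten-membered carbocycle with a trisubstituted olefin).**
- Risks: dimerisation at C1, no engagement of the hindered isopropenyl carbinol, and E/Z mixtures.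
- Fallback: it sets out from 14 and comes back at 15. It changes the substrate class and the origin of C9.
- Dess–Martin oxidation of 14 gives the 9-oxo analogue of 14 (isopropenyl ketone) F8.
- The ring is then closed onto the conjugated enone olefin with the same ruthenium catalyst. An sp2 C9 removes one transannular contact, and there is no allylic C–O group left to chelate ruthenium. The product is the 9-oxo analogue of 15 (macrocyclic Z-enone) F9.
- Reagent-controlled 1,2-reduction with (R)-Me-CBS and catecholborane at -78 °C resets C9 as S and returns 15.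

**Step 2 (enantioselectivity on the small, α-branched enal).**
- Risks: moderate ee and loss of the volatile product.
- Fallback: it sets out from 5 and comes back at 8.
- Zinc-mediated Barbier propargylation (propargyl bromide, Zn dust, THF/aq NH4Cl) gives racemic 2-methylhex-1-en-5-yn-3-ol F10.
- Sharpless kinetic resolution (Ti(OiPr)4, D-(-)-DIPT, t-BuOOH 0.6 equiv, 4 Å MS, CH2Cl2, -20 °C) epoxidises the R enantiomer to (1R)-1-[(2S)-2-methyloxiran-2-yl]but-3-yn-1-ol F11. It leaves 8, which is separated by chromatography (at most 50 %).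

## Further compounds

F1 | step 4 | 4-(but-3-en-1-yl)-2,5-dihydrofuran-2-ol | C=CCCC1=CC(O)OC1
F2 | step 4 | tert-butyldimethyl{[(3S)-2-methylhex-1-en-5-yn-3-yl]oxy}silane | C#CC[C@H](O[Si](C)(C)C(C)(C)C)C(C)=C
F3 | step 4 | methyl (5S)-5-[(tert-butyldimethylsilyl)oxy]-6-methylhept-6-en-2-ynoate | COC(=O)C#CC[C@H](O[Si](C)(C)C(C)(C)C)C(C)=C
F4 | step 4 | methyl (2Z,5S)-5-[(tert-butyldimethylsilyl)oxy]-2-(hydroxymethyl)-6-methylhepta-2,6-dienoate | COC(=O)/C(CO)=C\C[C@H](O[Si](C)(C)C(C)(C)C)C(C)=C
F5 | step 4 | methyl (2E,5S)-2-(bromomethyl)-5-[(tert-butyldimethylsilyl)oxy]-6-methylhepta-2,6-dienoate | COC(=O)/C(CBr)=C\C[C@H](O[Si](C)(C)C(C)(C)C)C(C)=C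
F6 | step 4 | 9-O-TBS ether of 12 | C=C1C(=O)O[C@H](/C=C(\CO)CCC=C)[C@@H]1C[C@H](O[Si](C)(C)C(C)(C)C)C(C)=C
F7 | step 4 | 6S,7S isomer of the 9-O-TBS ether | C=C1C(=O)O[C@@H](/C=C(\CO)CCC=C)[C@H]1C[C@H](O[Si](C)(C)C(C)(C)C)C(C)=C
F8 | step 6 | 9-oxo analogue of 14 (isopropenyl ketone) | C=C1C(=O)O[C@H](/C=C(\COC(=O)CC(C)C)CCC=C)[C@@H]1CC(=O)C(C)=C
F9 | step 6 | 9-oxo analogue of 15 (macrocyclic Z-enone) | C=C1C(=O)O[C@@H]2/C=C(\COC(=O)CC(C)C)CC/C=C(/C)C(=O)C[C@H]12
F10 | step 2 | racemic 2-methylhex-1-en-5-yn-3-ol | C#CCC(O)C(C)=C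
F11 | step 2 | (1R)-1-[(2S)-2-methyloxiran-2-yl]but-3-yn-1-ol | C#CC[C@@H](O)[C@]1(C)CO1
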